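Readings and results stem from a simulated flask on assumed constants; scatter was added.

At early times target comes first: at 0.833 h the south-west run reads 29.6 % target and 0.7 % over-reaction product. Late in the east run, at 80.0 min, it reads 12.2 % target and 64.4 % over-reaction product. So I ask how long target lives in each new flask against the time it is given.

| flask | substrate | reagent | initiator | temperature | remark | time |
|---|---|---|---|---|---|---|
| south-west | 2 M | 2.4 M | 67 mM | 45 °C | run made earlier |  |
| east | 2 M | 2.4 M | 150 mM | 67 °C | run made earlier |  |
| winter | 2.0 M | 2.40 M | 100 mM | 75 °C |  | 10 h |
| midnight | 2.0 M | 2.40 M | 100 mM | 55 °C |  | 10 h |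
| dawn | 2.0 M | 2.40 M | 100 mM | 35 °C |  | 10 h |

south-west run (percent of the substrate charged)

| time / h | over-reaction product / % | side product / % | substrate / % | target / % |
|---|---|---|---|---|
| 0.250 | 0.3 | 1.5 | 87.5 | 10.6 |
| 0.833 | 0.7 | 6.0 | 63.2 | 29.6 |
| 1.50 | 5.7 | 15.8 | 38.9 | 40.0 |
| 2.00 | 5.8 | 19.5 | 28.0 | 44.4 |
| 3.00 | 15.5 | 25.2 | 10.9 | 46.7 |
| 4.00 | 20.0 | 28.1 | 5.7 | 44.8 |
| 5.00 | 27.2 | 28.4 | 0 | 42.4 |

east run (percent of the substrate charged)

| time / min | over-reaction product / % | side product / % | substrate / % | target / % |
|---|---|---|---|---|
| 12.0 | 8.7 | 14.5 | 26.1 | 51.0 |
| 30.0 | 32.9 | 21.9 | 1.8 | 43.5 |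
| 40.0 | 44.0 | 20.3 | 1.1 | 36.6 |
| 60.0 | 56.1 | 21.5 | 0 | 22.7 |
| 80.0 | 64.4 | 21.4 | 0.7 | 12.2 |
| 90.0 | 67.5 | 19.8 | 0 | 13.4 |

(each reading ± 1 percentage point)

1. which of these there is most of at the end, counted by the substrate in it, winter (target / side product / substrate / over-reaction product)
2. which of these there is most of at the end, counted by the substrate in it, midnight (target / side product / substrate / over-reaction product)
3. which of these there is most of at the end, counted by the substrate in it, dawn (target / side product / substrate / over-reaction product)
4. amount of the one of these that there is most of at the end, in percent of the substrate charged, winter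
5. amount of the one of these that there is most of at the end, in percent of the substrate charged, midnight
6. amount of the one of these that there is most of at the end, in percent of the substrate charged, dawn

- a species is counted by the substrate in it: one ended chains A or side product counts as two
- the analysis behind the earlier runs scatters by 1 percentage point, standard deviation
- steps thought possible: reagent + chain carrier -> target + initiating radical; 2 initiating radical -> ended chains B; initiator -> 2 initiating radical; substrate + target -> side product; target -> over-reaction product; substrate + initiating radical -> chain carrier; 2 chain carrier -> ended chains A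

I build the flask up one process at a time, in fractions of the charge. With the main step by itself, substrate passes through chain carrier to target. Reagent stands at 1.20 equivalents, so substrate is the limiting reagent and in this first picture the charge ends as target.

Now I add target going on to over-reaction product, a first-order loss. In the east run, from 40.0 min to 80.0 min, target falls from 36.6 % to 12.2 % with substrate near 1.1 % or less, which gives a reading of 1.65 h⁻¹. In the south-west run, from 3.00 h to 5.00 h, over-reaction product gains 12 percentage points over a mean target of 44.5 %, which gives a reading of 0.131 h⁻¹. Both carry the scatter of 1 point. The runs differ in initiator too, but this step has none in it, so I give the gain to temperature: 0.115 K⁻¹ in natural logarithms, one power of ten for every 20.0 K.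

The constant times the time counts the lifetimes target is given. For winter that count is 41.3, and its base-ten logarithm is 1.62, the ageing exponent. Exponent zero means one lifetime. The count is 4.15 at midnight and 0.416 at dawn, so the exponents are 0.618 and −0.381. Target made at the start keeps a fraction 0.0158 at midnight and 0.660 at dawn.

Last I add the side product, which reads 28.4 % at 5.00 h in the south-west run and 21.4 % at 80.0 min in the east run. Winter, taking the reading of the hotter run, leaves 78.6 % for over-reaction product. Midnight, taking the mean of the two, gets 73.9 % over-reaction product. Dawn, taking the south-west reading and reckoned as if the charge became target at the start, has 47.2 % target, an estimate on the low side, since target made later has aged less.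

The forecast says over-reaction product at 79 % in winter, over-reaction product at 72 % at midnight and target at 52 % at dawn, on the ground that "Target is lost first order". My midnight stands higher and my dawn estimate lower, with the same species in each flask.

The flask gives over-reaction product at 77.0 % in winter, over-reaction product at 72.9 % at midnight and target at 50.7 % at dawn: the species of the forecast, its amounts within the tolerance. Dawn's target is a stage in time: at 100 h its exponent rises by one from −0.381 to 0.619, which is midnight's 0.618. There dawn holds 1.08 % target and 69.5 % over-reaction product, where midnight at 10 h holds 1.20 % target and winter, at exponent 1.62, holds 0 %.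

    reagent + chain carrier → target + initiating radical (k = 280 M⁻¹ s⁻¹, Ea = 42.0 kJ mol⁻¹)
    2 initiating radical → ended chains B (k = 1.40 × 10⁷ M⁻¹ s⁻¹, Ea = 17.0 kJ mol⁻¹)
    initiator → 2 initiating radical (k = 9.10 × 10⁻⁷ s⁻¹, Ea = 103 kJ mol⁻¹)
    substrate + target → side product (k = 2.00 × 10⁻⁵ M⁻¹ s⁻¹, Ea = 76.0 kJ mol⁻¹)
    target → over-reaction product (k = 1.20 × 10⁻⁵ s⁻¹, Ea = 97.0 kJ mol⁻¹)
    substrate + initiating radical → chain carrier (k = 1300 M⁻¹ s⁻¹, Ea = 41.0 kJ mol⁻¹)
    2 chain carrier → ended chains A (k = 2.00 × 10⁶ M⁻¹ s⁻¹, Ea = 27.0 kJ mol⁻¹)
    (constants at 35 °C)

A second flask is winter with initiator cut to 0.025 M. The exponent has no initiator in it, so it stays 1.62, which is 41.3 lifetimes, and I expect target to stand near zero. The flask gives 0 % target, 67.9 % over-reaction product and 31.9 % side product.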